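The earlier runs and the new flask come from a simulation with made-up constants, and the scatter is random.

Dawn, summer and dusk were the runs I had: the same starting material and free catalyst, with the reagent varied. Catalyst and reagent turn starting material into target.

| flask | starting material | reagent | free catalyst | remark | time |
|---|---|---|---|---|---|
| dawn | 0.10 M | 0.14 M | 5 mM | run made earlier |  |
| summer | 0.10 M | 0.25 M | 5 mM | run made earlier |  |
| dusk | 0.10 M | 0.75 M | 5 mM | run made earlier |  |
| grey | 0.10 M | 0.690 M | 5.0 mM |  | 25 min |
| red | 0.10 M | 0.280 M | 5.0 mM |  | 25 min |
| violet | 0.10 M | 0.110 M | 5.0 mM |  | 25 min |

| run | time / min | starting material / % | over-reaction product / % | catalyst intermediate C / % | target / % |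
|---|---|---|---|---|---|
| dawn | 1.33 | 97.1 | 0.5 | 2.9 | 1.0 |
| dawn | 3.00 | 95.2 | 0 | 0 | 1.2 |
| dawn | 8.00 | 92.9 | 0 | 2.0 | 5.8 |
| dawn | 20.0 | 84.1 | 0.1 | 1.3 | 13.2 |
| summer | 1.33 | 96.6 | 0 | 1.3 | 0.3 |
| summer | 3.00 | 97.1 | 0 | 1.3 | 3.0 |
| summer | 8.00 | 91.4 | 0 | 0.9 | 6.8 |
| summer | 20.0 | 79.4 | 0.8 | 2.4 | 18.0 |
| dusk | 2.00 | 96.0 | 0 | 3.5 | 1.4 |
| dusk | 6.00 | 89.2 | 0 | 3.3 | 7.2 |
| dusk | 12.0 | 81.8 | 1.0 | 4.3 | 14.0 |
| dusk | 20.0 | 73.0 | 0.8 | 1.7 | 21.5 |

(scatter of a reading: 1 percentage point)

- steps thought possible: starting material + free catalyst <-> catalyst intermediate A; reagent + catalyst intermediate A <-> catalyst intermediate B; catalyst intermediate B -> by-product + catalyst intermediate C; catalyst intermediate C -> free catalyst + target; reagent + target -> over-reaction product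

* which of these there is most of at the end, counted by the starting material in it, grey (starting material / target / catalyst intermediate C / over-reaction product)
* which of these there is most of at the end, counted by the starting material in it, red (starting material / target / catalyst intermediate C / over-reaction product)
* which of these there is most of at the end, counted by the starting material in it, violet (starting material / target / catalyst intermediate C / over-reaction product)
* amount of the one of these that there is most of at the end, in percent of the starting material charged, grey
* amount of the one of these that there is most of at the end, in percent of the starting material charged, red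
* amount of the one of these that there is most of at the end, in percent of the starting material charged, violet

I reckoned the rate and nothing else. I called k the loss constant (pseudo-first-order): the share of the starting material present that goes per minute, taken from a run's last reading. Dawn gave 0.00866 /min and dusk 0.0157 /min, so 5.36 times the reagent bought 1.81 times the constant, and k was climbing toward a ceiling. I drew k as ceiling times B/(B + H), with B the reagent concentration and H a constant of the runs. Those two runs gave a ceiling of 0.0194 /min and an H of 0.173 M, the half-point: the reagent concentration at which k stands at half the ceiling. That point was the zero of my scale. Summer, not used in drawing it, got 0.0114 /min, which leaves 79.6% at 20.0 min; the reading was 79.4%.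

By my reckoning grey started at 0.0155 /min and red at 0.0120 /min, both with reagent above H, and violet at 0.00752 /min, with reagent below it.

Two factors slowed them in my reckoning. Falling starting material took the rate by the end to 0.679 of its start in grey, 0.741 in red and 0.829 in violet. Reagent used one for one with starting material lowered k itself by the end to 0.990 of its start in grey, 0.963 in red and 0.899 in violet, so violet lost more this way than grey.

Taking the mean of k over each run, I expected 68.0% left in grey, 74.6% in red and 83.6% in violet. Even grey, faster than the others, kept more starting material than it lost.

The forecast gave starting material at 68% in grey, 74% in red, below mine, and 84% in violet, holding that “none of them goes far enough in 25 min for target to overtake it”.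

The flasks held starting material at 66.7% in grey, 74.5% in red and 84.1% in violet.

    starting material + free catalyst ⇌ catalyst intermediate A (K = 1.20 /M, k = 0.298 /M/s)
    reagent + catalyst intermediate A ⇌ catalyst intermediate B (K = 42.0 /M, k = 0.324 /M/s)
    catalyst intermediate B → by-product + catalyst intermediate C (k = 0.751 /s)
    catalyst intermediate C → free catalyst + target (k = 0.00696 /s)
    reagent + target → over-reaction product (k = 3.47 × 10⁻⁴ /M/s)

Through grey, catalyst intermediate B went on to catalyst intermediate C with 94.5% of the reagent free at 25.0 min, while catalyst intermediate C held 60.7% of the catalyst at 12.5 min and 55.7% at 25.0 min. Reagent on target ran behind that, with over-reaction product at 1.20% and then 4.66%. Read back, grey's constant stood at 83.7% of my ceiling and violet's at 35.9%, on the sides of the half-point where H had put them. Carried to grey read at 1.0 h, my start constant leaves 39.5%, but that flask held 32.9% starting material against 43.8% target.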